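Early on the ring in this flask climbs in equal steps, 14% after 4.00 h and 28% after 8.00 h, so you should first ask whether its rate can follow the fraction of charge left.

common to all: solid substrate 13 mM

|  | remark | time |
|---|---|---|
| east | the very flask that is asked about, followed so far |  |
| flask |  | 12 d |

east run (percent of the solid substrate charged)

| time / h | ring / % |
|---|---|
| 4.00 | 14 |
| 8.00 | 28 |
| 12.0 | 39 |
| 15.0 | 50 |
| 20.0 | 59 |
| 25.0 | 71 |

(standard deviation of a reading: 1.5 percentage points)

- given per volume of solution although it is solid: solid substrate
- at the start none of the solid substrate is in solution

1. the moment within 12 d at which there is most ring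
2. the amount of ring, in percent of the solid substrate charged, at that time
3. earliest time at which at least nineteen twentieths of that best amount are there, in d
4. latest time at which they still are, in d

With 86.0% left after the first step, such a rate gives a second step of 12.0%, smaller than the first by about the scatter, so the readings merely lean one way, and I take as my own reading a steady, zero-order supply from the solid.

Why, then, does the slope sink from 0.0350 h⁻¹ of the charge to 0.0210 h⁻¹ between 15.0 h and 25.0 h? On a steady supply that is ring being lost, and the fraction of slope left, 0.600 across 16.0 h, gives a loss constant of 0.0319 h⁻¹.

How much ring survives? Carried back to the start, the supply reckons to 0.0398 h⁻¹, so on this reading the charge lasts about 25.1 h. The loss number, the loss constant times that supply time, is 0.803, and the average portion kept, (1 − e^(−x))/x, is 68.7%. I therefore commit to that amount near 25.1 h.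

The forecast differs, with 97% at 12 d, open from 2 d to 12 d, a plateau “lasting to the end of the run”.

The flask gives 69.5% at 1.05 d, open from 0.955 d to 1.18 d.

    2 starting material ⇌ open dimer (K = 20.5 M⁻¹, k = 0.0371 M⁻¹ s⁻¹)
    starting material → ring (k = 1.90 × 10⁻⁴ s⁻¹)
    ring → over-reaction product (k = 7.80 × 10⁻⁶ s⁻¹)
    solid substrate ⇌ starting material, rate k4*(cs4 - [starting material]) while solid is left; crystals form when [starting material] > cs4 (solubility = 0.920 mM, k = 8.33 × 10⁻⁴ s⁻¹)

Ring in this flask then falls to 2.58% at 6.00 d, while over-reaction product reaches 97.4%; the portion kept was 68.7% by the reckoning from the readings and is 69.5% at the best time of this flask. For the neighbour flask charged with 22 mM, hold the supply in millimolar per hour and the loss constant as they were: the supply time reckons to 42.6 h, the loss number to 1.36, and the portion kept to 54.7%. At its best the neighbour flask gives 57.2%.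

(Readings and results are calculated from invented constants.)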